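If the green flask went on as it began, its substrate would lose the same fraction of what is left each day, so that fraction is worth reading first.

| setting | green | grey | flask |
|---|---|---|---|
| substrate | 0.10 M | 0.10 M | 0.10 M |
| reagent | 0.18 M | 0.18 M | 0.180 M |
| transfer agent | 0.10 M | 0.10 M | 0.100 M |
| scavenger | 0.10 M | 0.067 M | 0.100 M |
| initiator | 2 mM | 2 mM | 2.0 mM |
| remark | the very flask that is asked about, followed so far | run made earlier |  |
| time |  |  | 2.5 d |

green run (percent of the substrate charged)

| time / h | substrate / % | target / % |
|---|---|---|
| 1.33 | 98.4 | 1.1 |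
| 4.00 | 95.3 | 2.9 |
| 6.00 | 93.7 | 4.0 |
| 10.0 | 89.7 | 7.5 |
| 15.0 | 86.2 | 9.7 |
| 20.0 | 82.6 | 13.5 |
| 25.0 | 78.8 | 15.1 |

grey run (percent of the substrate charged)

| time / d | substrate / % | target / % |
|---|---|---|
| 0.208 | 93.0 | 4.6 |
| 0.333 | 91.0 | 6.9 |
| 0.500 | 87.9 | 8.3 |
| 0.625 | 85.4 | 10.5 |
| 1.04 | 79.0 | 15.6 |
| 1.67 | 70.5 | 21.3 |
| 2.50 | 62.7 | 26.9 |

(each reading ± 0.5 percentage points)

1. part of the substrate that has reacted at 2.5 d
2. share of the unused reagent that is free and not bound as idle adduct, at 2.5 d

- what has gone from substrate into another species counts as reacted, even if it can come back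
- the earlier runs do not show how much of reagent is bound; that part of a forecast is a guess

The fractional loss rate, a pseudo-first-order rate constant, is the natural logarithm of the charge over the substrate left, divided by the time; the last green reading gives 0.229 d⁻¹. Held to 2.5 d, this rate gives 43.6% reacted. That serves as a bound from above, since the grey flask's rate over its whole run reads lower, at 0.187 d⁻¹. The bound tightens with the later green readings, and the result remains a reading with their scatter: between 10.0 h and 25.0 h the green flask ran at 0.207 d⁻¹, and that pace, carried on from the last green reading, gives 41.8%.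

The bound from below is the grey flask itself, which had lost 37.3% at 2.50 d with less scavenger. At 25.0 h the green flask had lost 21.2% and the grey flask 21.0%, so the green flask is taken not to fall behind it.

The forecast gives 39.5% reacted, inside this bracket, and 90% free, with the words “Reagent should then stay mostly free”.

The flask gives 37.3% reacted, at the lower edge, and 92.4% free.

    initiator → 2 initiating radical (k = 5.70 × 10⁻⁶ s⁻¹)
    substrate + initiating radical → capped initiator + first chain carrier (k = 21000 M⁻¹ s⁻¹)
    reagent + first chain carrier → target + second chain carrier (k = 420 M⁻¹ s⁻¹)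
    substrate + second chain carrier → released group + first chain carrier (k = 660 M⁻¹ s⁻¹)
    transfer agent + first chain carrier → side product + idle radical (kL = 69.0 M⁻¹ s⁻¹)
    2 idle radical → ended radicals (k = 4.00 × 10⁸ M⁻¹ s⁻¹)
    2 second chain carrier → ended chains (k = 3.10 × 10⁷ M⁻¹ s⁻¹)
    reagent + released group ⇌ idle adduct, settled at all times (K = 25.0 M⁻¹)
    scavenger + released group → scavenged by-product (k = 2.40 × 10⁻⁴ M⁻¹ s⁻¹)
    substrate ⇌ dormant form (K = 0.390, k = 5.40 × 10⁻⁷ s⁻¹)

The flask's mean fractional loss rate comes to 0.187 d⁻¹, below 0.229 d⁻¹. The main reason the flask stands at 37.3% reacted is the reaction of transfer agent with first chain carrier: with that step taken away, the same flask reaches 89.1%. Initiator at 1.60 mM or 2.43 mM moves the flask's reacted part by 5 points. Scaled to the reagent charge of the neighbour with 0.11 M, 0.229 d⁻¹ gives 29.5%, and that flask stands lower, at 28.0%.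

The readings are simulated for substances that don't exist, and the scatter is random.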